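**Retrosynthetic overview**
1. Target 15 ⇐ bis-MOM ether 14 ⇐ keto diol 13 by anodic dehydrogenative closure of the O1–C2 bond; the oxolane is formed last and this step sets C2.
2. 13 ⇐ trans hydroxymethyl lactone 11 + aryllithium 12 (aryl ketone C–C bond, lactone opened); 11 ⇐ lactone 9 + formaldehyde (sets C4).
3. 9 ⇐ cyclopropane-fused lactone 6 + aryl Grignard 7 (homoconjugate opening, then Krapcho).
4. 6 ⇐ (R)-epichlorohydrin 3 + dimethyl malonate 4; cyclopropane and γ-lactone are formed first, and the bought stereocentre becomes C3.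
5. Both identical aryl groups come from one bromide 2, made from 5-bromo-2-methoxyphenol 1.

Assumption: the target oxolane is numbered O1, C2 (aryl), C3 (CH2OH), C4 (aroyl), C5, which makes the given SMILES (2S,3R,4S), all-trans.

**Route**

Step 1
Reactants: 1 5-bromo-2-methoxyphenol
Product: 2 4-bromo-1-methoxy-2-(methoxymethoxy)benzene
Conditions: NaH, THF, 0 °C; MOMCl, 0 °C → rt
Reagents that add atoms: chloromethyl methyl ether, COCCl
Why: Williamson-type O-alkylation of the sodium phenoxide masks the acidic phenol for the Grignard and aryllithium steps as an acetal that survives base, heat and the anode and leaves with dilute acid; no stereocentre is involved.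

Step 2
Reactants: 3 (R)-epichlorohydrin [(2R)-2-(chloromethyl)oxirane]; 4 dimethyl malonate
Product: 6 methyl (1S,5R)-2-oxo-3-oxabicyclo[3.1.0]hexane-1-carboxylate, via epoxide diester 5 (not isolated)
Conditions: NaOMe (1.1 equiv), MeOH, 0 °C → reflux
Reagents that add atoms: none
Why: tandem malonate alkylation–cyclopropanation–lactonisation: the malonate anion opens the epoxide of 3 at CH2, the alkoxide displaces chloride to give the transposed epoxide 5, the malonate carbanion opens 5 3-exo-tet with inversion at the bought stereocentre and the cis alkoxide lactonises, so C5 (R) derives from 3 and C1 (S) is fixed by the obligatory cis ring fusion.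

Step 3
Reactants: 6 methyl (1S,5R)-2-oxo-3-oxabicyclo[3.1.0]hexane-1-carboxylate; 2 4-bromo-1-methoxy-2-(methoxymethoxy)benzene
Product: 8 methyl (3S,4R)-4-{[4-methoxy-3-(methoxymethoxy)phenyl]methyl}-2-oxooxolane-3-carboxylate, via arylmagnesium bromide 7 (not isolated)
Conditions: 2 (1.3 equiv), Mg, THF, rt → 40 °C; then 6, CuI (10 mol%), THF, −30 → 0 °C; aq. NH4Cl
Reagents that add atoms: none
Why: copper-catalysed homoconjugate addition of aryl Grignard 7 to the doubly activated cyclopropane cleaves the C1–C6 bond by attack at the unsubstituted CH2 (C6), so the C5 stereocentre (now C4 of the lactone) is untouched and the malonate-type C3 settles trans.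

Step 4
Reactants: 8 methyl (3S,4R)-4-{[4-methoxy-3-(methoxymethoxy)phenyl]methyl}-2-oxooxolane-3-carboxylate
Product: 9 (4R)-4-{[4-methoxy-3-(methoxymethoxy)phenyl]methyl}oxolan-2-one
Conditions: LiCl, H2O, DMSO, 150 °C
Reagents that add atoms: none
Why: Krapcho dealkoxycarbonylation (chloride demethylation, loss of CO2, protonation by water) removes the ester; the C4 stereocentre is not alpha to a carbonyl and is unaffected.

Step 5
Reactants: 9 (4R)-4-{[4-methoxy-3-(methoxymethoxy)phenyl]methyl}oxolan-2-one
Product: 11 (3S,4R)-3-(hydroxymethyl)-4-{[4-methoxy-3-(methoxymethoxy)phenyl]methyl}oxolan-2-one, via lithium enolate 10 (not isolated)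
Conditions: LiN(iPr)2, THF, −78 °C; then CH2O (gas, from cracked paraformaldehyde), −78 → −40 °C; aq. NH4Cl
Reagents that add atoms: formaldehyde, C=O
Why: aldol addition of lithium enolate 10 to monomeric formaldehyde on the face anti to the C4 arylmethyl group gives the trans lactone, setting C3 (S), the future C4 of the target, under control of the epichlorohydrin-derived centre.

Step 6
Reactants: 11 (3S,4R)-3-(hydroxymethyl)-4-{[4-methoxy-3-(methoxymethoxy)phenyl]methyl}oxolan-2-one; 2 4-bromo-1-methoxy-2-(methoxymethoxy)benzene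
Product: 13 (2S,3R)-4-hydroxy-2-(hydroxymethyl)-1-[4-methoxy-3-(methoxymethoxy)phenyl]-3-{[4-methoxy-3-(methoxymethoxy)phenyl]methyl}butan-1-one, via aryllithium 12 (not isolated)
Conditions: 2 (2.4 equiv), n-BuLi, THF, −78 °C; then 11, −78 °C; aq. NH4Cl at −78 °C
Reagents that add atoms: none
Why: acyl substitution of the lactone by aryllithium 12 (the first equivalent is consumed by the hydroxyl) stops at the lithium hemiketal at −78 °C, which releases the aryl ketone only on quench, so there is no over-addition and the alpha stereocentre is never enolised.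

Step 7
Reactants: 13 (2S,3R)-4-hydroxy-2-(hydroxymethyl)-1-[4-methoxy-3-(methoxymethoxy)phenyl]-3-{[4-methoxy-3-(methoxymethoxy)phenyl]methyl}butan-1-one
Product: 14 [4-methoxy-3-(methoxymethoxy)phenyl]{(3S,4R,5S)-4-(hydroxymethyl)-5-[4-methoxy-3-(methoxymethoxy)phenyl]oxolan-3-yl}methanone
Conditions: undivided cell, graphite felt anode, Pt cathode, constant current 2 mA cm−2, 2.2 F mol−1, nBu4NBF4 (0.1 M), 2,6-lutidine (2.5 equiv), CH2Cl2/(CF3)2CHOH 9:1, 0.01 M, 0 °C
Reagents that add atoms: none
Why: Proposed new method: anodic dehydrogenative benzylic C–H/O–H cycloetherification, in which the electrode oxidises only the alkyl-substituted dialkoxyarene (ring A; the aroyl ring B is estimated to be several tenths of a volt harder to oxidise and is too electron-poor for Friedel–Crafts capture), 2,6-lutidine removes a benzylic proton from the radical cation, a second electron transfer gives the para-methoxy-stabilised benzylic cation, and the CH2OH group alpha to the ketone captures it 5-exo through an envelope with the aryl group anti to the C3 CH2OH substituent, setting C2 (S) trans to C3 (reversible ionisation of the para-methoxybenzylic ether lets any cis isomer equilibrate to trans), while lutidinium is reduced to H2 at the cathode; the closest known reaction types are anodic benzylic alkoxylation of 4-methoxyalkylbenzenes and quinone-mediated oxidative cycloetherification of dibenzylbutanediols, neither shown for an electrochemical closure to a 2-aryl-3,4-disubstituted oxolane carrying a free beta-hydroxy ketone.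

Step 8
Reactants: 14 [4-methoxy-3-(methoxymethoxy)phenyl]{(3S,4R,5S)-4-(hydroxymethyl)-5-[4-methoxy-3-(methoxymethoxy)phenyl]oxolan-3-yl}methanone
Product: 15 (3-hydroxy-4-methoxyphenyl)[(3S,4R,5S)-5-(3-hydroxy-4-methoxyphenyl)-4-(hydroxymethyl)oxolan-3-yl]methanone
Conditions: 2 M aq. HCl, THF, 45 °C
Reagents that add atoms: none
Why: acid hydrolysis of the two aryl methoxymethyl acetals frees the phenols; the conditions are too mild to enolise the aryl ketone appreciably, and any reversible ionisation at C2 returns the favoured all-trans oxolane.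

**Compound list**
1 | 5-bromo-2-methoxyphenol | COc1ccc(Br)cc1O | starting material
2 | 4-bromo-1-methoxy-2-(methoxymethoxy)benzene | COCOc1cc(Br)ccc1OC | intermediate
3 | (R)-epichlorohydrin, (2R)-2-(chloromethyl)oxirane | ClC[C@H]1CO1 | starting material
4 | dimethyl malonate | COC(=O)CC(=O)OC | starting material
5 | dimethyl 2-{[(2R)-oxiran-2-yl]methyl}propanedioate (not isolated) | COC(=O)C(C[C@@H]1CO1)C(=O)OC | intermediate
6 | methyl (1S,5R)-2-oxo-3-oxabicyclo[3.1.0]hexane-1-carboxylate | COC(=O)[C@]12C[C@H]1COC2=O | intermediate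
7 | [4-methoxy-3-(methoxymethoxy)phenyl]magnesium bromide (not isolated) | COCOc1cc([Mg]Br)ccc1OC | intermediate
8 | methyl (3S,4R)-4-{[4-methoxy-3-(methoxymethoxy)phenyl]methyl}-2-oxooxolane-3-carboxylate | COC(=O)[C@@H]1[C@@H](Cc2ccc(OC)c(OCOC)c2)COC1=O | intermediate
9 | (4R)-4-{[4-methoxy-3-(methoxymethoxy)phenyl]methyl}oxolan-2-one | O=C1C[C@@H](Cc2ccc(OC)c(OCOC)c2)CO1 | intermediate
10 | lithium (4R)-4-{[4-methoxy-3-(methoxymethoxy)phenyl]methyl}-4,5-dihydrofuran-2-olate (not isolated) | [Li]OC1=C[C@@H](Cc2ccc(OC)c(OCOC)c2)CO1 | intermediate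
11 | (3S,4R)-3-(hydroxymethyl)-4-{[4-methoxy-3-(methoxymethoxy)phenyl]methyl}oxolan-2-one | OC[C@@H]1[C@@H](Cc2ccc(OC)c(OCOC)c2)COC1=O | intermediate
12 | [4-methoxy-3-(methoxymethoxy)phenyl]lithium (not isolated) | COCOc1cc([Li])ccc1OC | intermediate
13 | (2S,3R)-4-hydroxy-2-(hydroxymethyl)-1-[4-methoxy-3-(methoxymethoxy)phenyl]-3-{[4-methoxy-3-(methoxymethoxy)phenyl]methyl}butan-1-one | O=C(c1ccc(OC)c(OCOC)c1)[C@H](CO)[C@H](CO)Cc1ccc(OC)c(OCOC)c1 | intermediate
14 | [4-methoxy-3-(methoxymethoxy)phenyl]{(3S,4R,5S)-4-(hydroxymethyl)-5-[4-methoxy-3-(methoxymethoxy)phenyl]oxolan-3-yl}methanone | COc1ccc(C(=O)[C@@H]2CO[C@H](c3ccc(OC)c(OCOC)c3)[C@H]2CO)cc1OCOC | intermediate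
15 | (3-hydroxy-4-methoxyphenyl)[(3S,4R,5S)-5-(3-hydroxy-4-methoxyphenyl)-4-(hydroxymethyl)oxolan-3-yl]methanone (CNP0234761.1) | COc1ccc(C(=O)[C@@H]2CO[C@H](c3ccc(OC)c(O)c3)[C@H]2CO)cc1O | target

**Step count and risks**

Total steps: 8. Longest linear sequence: 7 (steps 2–8, from 3).

Steps most likely to fail:

Step 7 (the proposed anodic ring closure). The risks are over-oxidation of the product's benzylic ether, dehydrodimerisation of ring A, and dehydration of the beta-hydroxy ketone. The fallback sets out from 13 and comes back at 14. Treat 13 with stoichiometric DDQ (1.2 equiv) in dry CH2Cl2 over 4 Å sieves at 0 °C → rt. This replaces electrode-driven electron transfer by thermal hydride abstraction from the ring A benzylic CH2 by a quinone, the known oxidative cycloetherification used to make 7,9'-epoxylignans. The same benzylic cation is trapped by the same hydroxyl, and no further compound is made (F0).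

Step 5 (hydroxymethylation with gaseous formaldehyde). The risks are double addition, retro-aldol and dehydration to the alpha-methylene lactone. The fallback sets out from 9 and comes back at 11. Alkylate lithium enolate 10 (LiN(iPr)2, THF, −78 °C) with benzyl chloromethyl ether, a formaldehyde cation equivalent. This gives, anti to the arylmethyl group, (3S,4R)-3-[(benzyloxy)methyl]-4-{[4-methoxy-3-(methoxymethoxy)phenyl]methyl}oxolan-2-one F1. Hydrogenolysis of the benzyl ether (H2, Pd/C, EtOAc, rt) then gives 11.

Step 6 (aryllithium addition to the free hydroxy lactone). The risks are over-addition, enolisation and retro-aldol of the beta-alkoxide. The fallback sets out from 11 and comes back at 13.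
- Open the lactone with Me(MeO)NH·HCl and i-PrMgCl (THF, −20 °C) to the Weinreb amide diol (2S,3R)-4-hydroxy-2-(hydroxymethyl)-N-methoxy-N-methyl-3-{[4-methoxy-3-(methoxymethoxy)phenyl]methyl}butanamide F2.
- Silylate both hydroxyls (Et3SiCl, imidazole, CH2Cl2) to its bis(triethylsilyl) ether F3.
- Add aryllithium 12 (from 2 and n-BuLi, THF, −78 → 0 °C); the chelated tetrahedral intermediate cannot over-add and gives the aryl ketone bis(triethylsilyl) ether F4.
- Remove the silyl groups (AcOH/THF/H2O 3:1:1, rt) to return 13.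

Further compounds
F0 | step 7 | none | none
F1 | step 5 | (3S,4R)-3-[(benzyloxy)methyl]-4-{[4-methoxy-3-(methoxymethoxy)phenyl]methyl}oxolan-2-one | C(OCc1ccccc1)[C@@H]2[C@@H](Cc3ccc(OC)c(OCOC)c3)COC2=O
F2 | step 6 | (2S,3R)-4-hydroxy-2-(hydroxymethyl)-N-methoxy-N-methyl-3-{[4-methoxy-3-(methoxymethoxy)phenyl]methyl}butanamide | CON(C)C(=O)[C@H](CO)[C@H](CO)Cc1ccc(OC)c(OCOC)c1
F3 | step 6 | (2S,3R)-N-methoxy-N-methyl-3-{[4-methoxy-3-(methoxymethoxy)phenyl]methyl}-4-[(triethylsilyl)oxy]-2-{[(triethylsilyl)oxy]methyl}butanamide | CON(C)C(=O)[C@H](CO[Si](CC)(CC)CC)[C@H](CO[Si](CC)(CC)CC)Cc1ccc(OC)c(OCOC)c1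
F4 | step 6 | (2S,3R)-1-[4-methoxy-3-(methoxymethoxy)phenyl]-3-{[4-methoxy-3-(methoxymethoxy)phenyl]methyl}-4-[(triethylsilyl)oxy]-2-{[(triethylsilyl)oxy]methyl}butan-1-one | O=C(c1ccc(OC)c(OCOC)c1)[C@H](CO[Si](CC)(CC)CC)[C@H](CO[Si](CC)(CC)CC)Cc1ccc(OC)c(OCOC)c1
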